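**Strategy.** Numbering: cyclohexane C1 (the CH bonded to the oxane) to C6, with Cl on C3 and Br and CH3 on C4; oxane O1', C2' to C6'. The carbocycle is closed last, at C4–C5. The precursor is an acyclic ethyl ketone whose C1 already carries the finished bromo-oxane, a vinyl group (C6=C5) and the CH2C(=O)CH2CH3 arm (C2, C3, C4). A PdCl2(MeCN)2-catalysed 6-endo hydroalkylation adds the enolisable C4–H across C5=C6; it exploits the 3-butenyl ketone relation of C4 and C5 around C1. One operation gives the 2-methylcyclohexanone, whose C3 carbonyl then relays C1 to C4 (axial Br) and C3 (Cl). A single Sharpless epoxidation controls C6', C1, C5' and C3'.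

Key step: step 11

Remark: the descriptor of C1 changes from R (compounds 9–14) to S (15–18) and back to R (19–23) only because the CIP ranks of its neighbours change; no bond at C1 is touched after step 4.

Step 1
Reactants: 1 acrolein (prop-2-enal); 2 ethyl 2-(triphenyl-λ5-phosphanylidene)propanoate
Product: 3 ethyl (2E)-2-methylpenta-2,4-dienoate
Conditions: CH2Cl2, 0 °C to rt
Reagents that add atoms: none
Why: Wittig olefination with a stabilised ylide adds only to the aldehyde and should give the (E)-trisubstituted alkene.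

Step 2
Reactants: 3 ethyl (2E)-2-methylpenta-2,4-dienoate
Product: 4 (2E)-2-methylpenta-2,4-dien-1-ol
Conditions: i-Bu2AlH, CH2Cl2, −78 °C
Reagents that add atoms: none
Why: 1,2-reduction of the conjugated ester by the aluminium hydride should give the allylic alcohol without touching the diene.

Step 3
Reactants: 4 (2E)-2-methylpenta-2,4-dien-1-ol
Product: 5 [(2R,3R)-3-ethenyl-2-methyloxiran-2-yl]methanol
Conditions: Ti(OiPr)4 (cat.), D-(−)-diethyl tartrate (cat.), t-BuOOH, 4 Å molecular sieves, CH2Cl2, −20 °C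
Reagents that add atoms: tert-butyl hydroperoxide CC(C)(C)OO
Why: Sharpless asymmetric epoxidation oxidises only the hydroxyl-bound trisubstituted alkene, and the D-(−)-tartrate catalyst should deliver oxygen to the face that gives the (2R,3R)-epoxide, which fixes C6' and prepares C1.

Step 4
Reactants: 5 [(2R,3R)-3-ethenyl-2-methyloxiran-2-yl]methanol; 6 but-1-yne
Product: 9 (2S,3R)-3-ethenyl-2-methylhept-4-yne-1,2-diol, via lithium but-1-ynide 7 (not isolated), via diethyl(but-1-yn-1-yl)aluminium 8 (not isolated)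
Conditions: 6, n-BuLi, toluene, 0 °C; Et2AlCl; then 5, 0 °C to rt; aqueous Rochelle salt
Reagents that add atoms: none
Why: Ring opening of a 2,3-epoxy alcohol by an alkynylaluminium reagent occurs at C3 (here the allylic carbon, C2 being quaternary) by anti SN2 attack, so inversion sets C1 relative to C6'.

Step 5
Reactants: 9 (2S,3R)-3-ethenyl-2-methylhept-4-yne-1,2-diol
Product: 10 (2S,3R)-3-ethenyl-2-hydroxy-2-methylhept-4-ynal
Conditions: IBX, DMSO, rt
Reagents that add atoms: none
Why: IBX oxidation should convert the primary alcohol of the 1,2-diol into the aldehyde without glycol cleavage and leave the tertiary alcohol.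

Step 6
Reactants: 10 (2S,3R)-3-ethenyl-2-hydroxy-2-methylhept-4-ynal; 11 allylmagnesium bromide (CH2=CHCH2MgBr)
Product: 12 (4S,5S,6R)-6-ethenyl-5-methyldec-1-en-7-yne-4,5-diol
Conditions: 11 (3 equiv), THF, −78 °C
Reagents that add atoms: none
Why: Chelation-controlled Grignard addition (Cram chelate through the magnesium alkoxide of the α-hydroxyl) should bring the allyl group in from the methyl side of C6', away from the branched C1, which sets C5' as 4S.

Step 7
Reactants: 12 (4S,5S,6R)-6-ethenyl-5-methyldec-1-en-7-yne-4,5-diol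
Product: 13 (4S,5S,6R)-6-ethenyl-5-hydroxy-5-methyldec-1-en-7-yn-4-yl acetate
Conditions: Ac2O, pyridine, DMAP (cat.), CH2Cl2, 0 °C
Reagents that add atoms: acetic anhydride CC(=O)OC(C)=O
Why: Acylation should occur only at the secondary alcohol, and the acetate keeps O5' out of steps 8, 10 and 11.

Step 8
Reactants: 13 (4S,5S,6R)-6-ethenyl-5-hydroxy-5-methyldec-1-en-7-yn-4-yl acetate
Product: 15 (4S,5S,6S)-6-ethenyl-5-hydroxy-5-methyl-8-oxodec-1-en-4-yl acetate, via cyclic enol ether 14 (not isolated)
Conditions: Ph3PAuNTf2 (2 mol %), THF, rt; then H2O, TsOH·H2O (cat.), rt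
Reagents that add atoms: water O
Why: Gold-catalysed 5-endo-dig hydroalkoxylation of the homopropargylic tertiary alcohol puts oxygen on the distal alkyne carbon, and hydrolysis of the enol ether should give the C3 ketone regiospecifically (alkyne hydration directed by a neighbouring hydroxyl).

Step 9
Reactants: 15 (4S,5S,6S)-6-ethenyl-5-hydroxy-5-methyl-8-oxodec-1-en-4-yl acetate; 16 2-methylbut-2-ene
Product: 17 (5S,6S,7S)-7-ethenyl-6-hydroxy-2,6-dimethyl-9-oxoundec-2-en-5-yl acetate
Conditions: second-generation Grubbs catalyst (5 mol %), 16 (excess), CH2Cl2, 40 °C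
Reagents that add atoms: none
Why: Olefin cross-metathesis should convert the unhindered allyl terminus into the prenyl group, while the vinyl group on the branched C1 next to quaternary C6' is too hindered to react.

Step 10
Reactants: 17 (5S,6S,7S)-7-ethenyl-6-hydroxy-2,6-dimethyl-9-oxoundec-2-en-5-yl acetate
Product: 18 (2S,3S,5S)-5-bromo-2,6,6-trimethyl-2-[(3S)-5-oxohept-1-en-3-yl]oxan-3-yl acetate
Conditions: 2,4,4,6-tetrabromocyclohexa-2,5-dienone, CH2Cl2, 0 °C to rt
Reagents that add atoms: 2,4,4,6-tetrabromocyclohexa-2,5-dienone O=C1C(Br)=CC(Br)(Br)C=C1Br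
Why: Bromoetherification: the tertiary C6'–OH opens the bromonium ion of the electron-rich prenyl alkene at C2' (6-endo, Markovnikov) through a chair with the C1 branch equatorial, which should place Br equatorial at C3', trans to the axial acetate.

Step 11
Reactants: 18 (2S,3S,5S)-5-bromo-2,6,6-trimethyl-2-[(3S)-5-oxohept-1-en-3-yl]oxan-3-yl acetate
Product: 19 (2S,3S,5S)-5-bromo-2,6,6-trimethyl-2-[(1R,4R)-4-methyl-3-oxocyclohexyl]oxan-3-yl acetate
Conditions: PdCl2(MeCN)2 (10 mol %), CuCl2 (30 mol %), HCl (cat., dioxane solution), dioxane, 70 °C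
Reagents that add atoms: none
Why: The divalent palladium catalyst binds the C5=C6 vinyl group and the enol of the ethyl ketone (C3=C4) adds anti at the terminal carbon C5; the alkylpalladium at C6 then migrates by β-hydride elimination and re-addition to a palladium enolate that HCl protonates, so C4–H is added across the alkene and the metal is returned. The closest known reaction type is the PdCl2(MeCN)2/CuCl2/HCl-catalysed intramolecular hydroalkylation of 3-butenyl ketones, a metal-mediated relative of the Conia-ene reaction. The ring C4–C5–C6–C1–C2–C3 closes in a 6-endo-trig mode with the enol double bond also inside the ring (enolendo). The only new stereocentre, C4, is epimerisable α to the carbonyl and should settle with methyl equatorial, trans to the equatorial C1 substituent; it is erased by enolisation in step 12, and C1 is not touched as long as the palladium hydride stays bound during migration. The step needs regioselectivity (C4 enol, attack at C5) and chemoselectivity: the C2 enol could only form a three- or four-membered ring, C5 is the unhindered terminus whereas C6 is flanked by the branched C1, the prenyl alkene is already consumed in the oxane, and O5' is acetylated so that no hydroxyl can add to the palladium-bound alkene.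

Step 12
Reactants: 19 (2S,3S,5S)-5-bromo-2,6,6-trimethyl-2-[(1R,4R)-4-methyl-3-oxocyclohexyl]oxan-3-yl acetate
Product: 20 (2S,3S,5S)-5-bromo-2-[(1R,4S)-4-bromo-4-methyl-3-oxocyclohexyl]-2,6,6-trimethyloxan-3-yl acetate
Conditions: Br2 (1 equiv), AcOH, rt
Reagents that add atoms: bromine BrBr
Why: Acid-catalysed α-bromination goes through the more substituted enol (C3=C4); axial attack on the ring anchored by the equatorial C1 substituent, and HBr equilibration to the same axial-Br/equatorial-CH3 epimer, should put Br on C4 cis to the C1 substituent.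

Step 13
Reactants: 20 (2S,3S,5S)-5-bromo-2-[(1R,4S)-4-bromo-4-methyl-3-oxocyclohexyl]-2,6,6-trimethyloxan-3-yl acetate
Product: 21 (2S,3S,5S)-5-bromo-2-[(1R,3R,4S)-4-bromo-3-hydroxy-4-methylcyclohexyl]-2,6,6-trimethyloxan-3-yl acetate
Conditions: NaBH4, MeOH, −40 °C
Reagents that add atoms: none
Why: Hydride should add axially, anti to the axial C4–Br bond (Felkin–Anh/Cornforth polar control), to give the equatorial C3 alcohol cis to bromine, a bromohydrin that cannot close to an epoxide.

Step 14
Reactants: 21 (2S,3S,5S)-5-bromo-2-[(1R,3R,4S)-4-bromo-3-hydroxy-4-methylcyclohexyl]-2,6,6-trimethyloxan-3-yl acetate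
Product: 22 (2S,3S,5S)-5-bromo-2-[(1R,3S,4S)-4-bromo-3-chloro-4-methylcyclohexyl]-2,6,6-trimethyloxan-3-yl acetate
Conditions: Ph3P, N-chlorosuccinimide, THF, 0 to 40 °C
Reagents that add atoms: N-chlorosuccinimide O=C1CCC(=O)N1Cl
Why: Appel-type chlorination: chloride displaces the equatorial alkoxyphosphonium by SN2 along the axial trajectory (no anti-periplanar hydrogen for E2, bromine gauche and so not participating), and inversion should give the axial chloride trans-diaxial to bromine.

Step 15
Reactants: 22 (2S,3S,5S)-5-bromo-2-[(1R,3S,4S)-4-bromo-3-chloro-4-methylcyclohexyl]-2,6,6-trimethyloxan-3-yl acetate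
Product: 23 (2S,3S,5S)-5-bromo-2-[(1R,3S,4S)-4-bromo-3-chloro-4-methylcyclohexyl]-2,6,6-trimethyloxan-3-ol
Conditions: i-Bu2AlH, CH2Cl2, −78 °C
Reagents that add atoms: none
Why: Reductive cleavage of the hindered acetate at low temperature is non-basic and should leave the tertiary bromide and the vicinal bromochloride untouched (ester reduction).

**Compound list**

1 | acrolein (prop-2-enal) | C=CC=O | starting material
2 | ethyl 2-(triphenyl-λ5-phosphanylidene)propanoate | CCOC(=O)C(C)=P(c1ccccc1)(c1ccccc1)c1ccccc1 | starting material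
3 | ethyl (2E)-2-methylpenta-2,4-dienoate | CCOC(=O)/C(C)=C/C=C | intermediate
4 | (2E)-2-methylpenta-2,4-dien-1-ol | OC/C(C)=C/C=C | intermediate
5 | [(2R,3R)-3-ethenyl-2-methyloxiran-2-yl]methanol | OC[C@@]1(C)O[C@@H]1C=C | intermediate
6 | but-1-yne | CCC#C | starting material
7 | lithium but-1-ynide | [Li]C#CCC | intermediate
8 | diethyl(but-1-yn-1-yl)aluminium | CCC#C[Al](CC)CC | intermediate
9 | (2S,3R)-3-ethenyl-2-methylhept-4-yne-1,2-diol | OC[C@@](C)(O)[C@H](C=C)C#CCC | intermediate
10 | (2S,3R)-3-ethenyl-2-hydroxy-2-methylhept-4-ynal | O=C[C@@](C)(O)[C@H](C=C)C#CCC | intermediate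
11 | allylmagnesium bromide | C=CC[Mg]Br | starting material
12 | (4S,5S,6R)-6-ethenyl-5-methyldec-1-en-7-yne-4,5-diol | C=CC[C@H](O)[C@@](C)(O)[C@H](C=C)C#CCC | intermediate
13 | (4S,5S,6R)-6-ethenyl-5-hydroxy-5-methyldec-1-en-7-yn-4-yl acetate | C=CC[C@H](OC(C)=O)[C@@](C)(O)[C@H](C=C)C#CCC | intermediate
14 | (1S)-1-[(2S,3R)-3-ethenyl-5-ethyl-2-methyl-2,3-dihydrofuran-2-yl]but-3-en-1-yl acetate | CCC1=C[C@@H](C=C)[C@](C)(O1)[C@H](CC=C)OC(C)=O | intermediate
15 | (4S,5S,6S)-6-ethenyl-5-hydroxy-5-methyl-8-oxodec-1-en-4-yl acetate | C=CC[C@H](OC(C)=O)[C@@](C)(O)[C@H](C=C)CC(=O)CC | intermediate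
16 | 2-methylbut-2-ene | CC=C(C)C | starting material
17 | (5S,6S,7S)-7-ethenyl-6-hydroxy-2,6-dimethyl-9-oxoundec-2-en-5-yl acetate | CC(C)=CC[C@H](OC(C)=O)[C@@](C)(O)[C@H](C=C)CC(=O)CC | intermediate
18 | (2S,3S,5S)-5-bromo-2,6,6-trimethyl-2-[(3S)-5-oxohept-1-en-3-yl]oxan-3-yl acetate | CC1(C)O[C@@](C)([C@H](C=C)CC(=O)CC)[C@@H](OC(C)=O)C[C@@H]1Br | intermediate
19 | (2S,3S,5S)-5-bromo-2,6,6-trimethyl-2-[(1R,4R)-4-methyl-3-oxocyclohexyl]oxan-3-yl acetate | CC1(C)O[C@@](C)([C@@H]2CC[C@@H](C)C(=O)C2)[C@@H](OC(C)=O)C[C@@H]1Br | intermediate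
20 | (2S,3S,5S)-5-bromo-2-[(1R,4S)-4-bromo-4-methyl-3-oxocyclohexyl]-2,6,6-trimethyloxan-3-yl acetate | CC1(C)O[C@@](C)([C@@H]2CC[C@](C)(Br)C(=O)C2)[C@@H](OC(C)=O)C[C@@H]1Br | intermediate
21 | (2S,3S,5S)-5-bromo-2-[(1R,3R,4S)-4-bromo-3-hydroxy-4-methylcyclohexyl]-2,6,6-trimethyloxan-3-yl acetate | CC1(C)O[C@@](C)([C@@H]2CC[C@](C)(Br)[C@H](O)C2)[C@@H](OC(C)=O)C[C@@H]1Br | intermediate
22 | (2S,3S,5S)-5-bromo-2-[(1R,3S,4S)-4-bromo-3-chloro-4-methylcyclohexyl]-2,6,6-trimethyloxan-3-yl acetate | CC1(C)O[C@@](C)([C@@H]2CC[C@](C)(Br)[C@@H](Cl)C2)[C@@H](OC(C)=O)C[C@@H]1Br | intermediate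
23 | (2S,3S,5S)-5-bromo-2-[(1R,3S,4S)-4-bromo-3-chloro-4-methylcyclohexyl]-2,6,6-trimethyloxan-3-ol | CC1(C)O[C@@](C)([C@@H]2CC[C@](C)(Br)[C@@H](Cl)C2)[C@@H](O)C[C@@H]1Br | target

**Totals.** Total step count: 15. Longest linear sequence: 15 steps (from acrolein 1).

**Steps most likely to fail**

Step 11 (key step). What may go wrong: loss of the palladium hydride during chain-walking, which would scramble C1 or isomerise the vinyl group; 5-exo attack at C6; or acid-promoted opening of the bromo-oxane at 70 °C. The fallback replaces alkene activation by a polar enolate alkylation; it sets out from 18 and comes back at 19. The vinyl group of 18 is hydroborated with 9-BBN (THF, 0 °C, faster than ketone reduction) and oxidised with NaBO3·4H2O to the primary alcohol (2S,3S,5S)-5-bromo-2-[(3R)-1-hydroxy-5-oxoheptan-3-yl]-2,6,6-trimethyloxan-3-yl acetate F1. I2, Ph3P and imidazole (CH2Cl2, 0 °C) convert it into the iodide (2S,3S,5S)-5-bromo-2-[(3S)-1-iodo-5-oxoheptan-3-yl]-2,6,6-trimethyloxan-3-yl acetate F2. KN(SiMe3)2 (THF, −78 to 0 °C) then closes C4–C5 by 6-(enolendo)-exo-tet alkylation of the equilibrating ketone enolate (the C2 enolate could only give a cyclobutane) to give 19.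

Step 14. What may go wrong: the SN2 displacement at C3, next to the quaternary C4, may stall, or the alkoxyphosphonium may ionise with ring contraction or elimination. The fallback introduces chloride by allylic substitution and bromide by ionic HBr addition; it sets out from 20 and comes back at 22. Dehydrobromination of 20 with LiBr and Li2CO3 (DMF, 120 °C; anti elimination of the axial bromide with the axial C5–H) gives the enone (2S,3S,5S)-5-bromo-2,6,6-trimethyl-2-[(1R)-4-methyl-5-oxocyclohex-3-en-1-yl]oxan-3-yl acetate F3. NaBH4 with CeCl3·7H2O (MeOH, −78 °C; Luche reduction, axial hydride) gives the cis allylic alcohol (2S,3S,5S)-5-bromo-2-[(1R,5R)-5-hydroxy-4-methylcyclohex-3-en-1-yl]-2,6,6-trimethyloxan-3-yl acetate F4. N-Chlorosuccinimide and Me2S (CH2Cl2, −20 °C; Corey–Kim chlorination, SN2 inversion at the unhindered allylic carbinol) give the trans allylic chloride (2S,3S,5S)-5-bromo-2-[(1R,5S)-5-chloro-4-methylcyclohex-3-en-1-yl]-2,6,6-trimethyloxan-3-yl acetate F5. Anhydrous HBr (CH2Cl2, −40 °C) then adds in the Markovnikov sense, H to C5 and Br to C4 anti to chlorine through a bridged chloronium ion, to give 22.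

Step 10. What may go wrong: low conversion in the bromonium cyclisation, competing 5-exo closure at C3', allylic bromination, or poor face selectivity at C3'. The fallback uses reversible oxymercuration followed by stereoretentive bromodemercuration; it sets out from 17 and comes back at 18. Hg(OCOCF3)2 (MeNO2, 0 °C; then aqueous KBr) cyclises 17 under thermodynamic control in the Markovnikov 6-endo sense to the equatorial organomercurial bromo{(3S,5S,6S)-5-(acetyloxy)-2,2,6-trimethyl-6-[(3S)-5-oxohept-1-en-3-yl]oxan-3-yl}mercury F6. Br2 (1 equiv) in pyridine at −40 °C in the dark should cleave the C–Hg bond with retention, faster than it adds to the monosubstituted vinyl group, to give 18.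

**Further compounds**

F1 | step 11 | (2S,3S,5S)-5-bromo-2-[(3R)-1-hydroxy-5-oxoheptan-3-yl]-2,6,6-trimethyloxan-3-yl acetate | CC1(C)O[C@@](C)([C@H](CCO)CC(=O)CC)[C@@H](OC(C)=O)C[C@@H]1Br
F2 | step 11 | (2S,3S,5S)-5-bromo-2-[(3S)-1-iodo-5-oxoheptan-3-yl]-2,6,6-trimethyloxan-3-yl acetate | CC1(C)O[C@@](C)([C@H](CCI)CC(=O)CC)[C@@H](OC(C)=O)C[C@@H]1Br
F3 | step 14 | (2S,3S,5S)-5-bromo-2,6,6-trimethyl-2-[(1R)-4-methyl-5-oxocyclohex-3-en-1-yl]oxan-3-yl acetate | CC1(C)O[C@@](C)([C@@H]2CC=C(C)C(=O)C2)[C@@H](OC(C)=O)C[C@@H]1Br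
F4 | step 14 | (2S,3S,5S)-5-bromo-2-[(1R,5R)-5-hydroxy-4-methylcyclohex-3-en-1-yl]-2,6,6-trimethyloxan-3-yl acetate | CC1(C)O[C@@](C)([C@@H]2CC=C(C)[C@H](O)C2)[C@@H](OC(C)=O)C[C@@H]1Br
F5 | step 14 | (2S,3S,5S)-5-bromo-2-[(1R,5S)-5-chloro-4-methylcyclohex-3-en-1-yl]-2,6,6-trimethyloxan-3-yl acetate | CC1(C)O[C@@](C)([C@@H]2CC=C(C)[C@@H](Cl)C2)[C@@H](OC(C)=O)C[C@@H]1Br
F6 | step 10 | bromo{(3S,5S,6S)-5-(acetyloxy)-2,2,6-trimethyl-6-[(3S)-5-oxohept-1-en-3-yl]oxan-3-yl}mercury | CC1(C)O[C@@](C)([C@H](C=C)CC(=O)CC)[C@@H](OC(C)=O)C[C@@H]1[Hg]Br
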